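**Assumptions (one line each)**
- (2E,6E)-Farnesol is commercial, as are (S)-Me-CBS-free reagents, 4-bromo-2,5-dimethoxybenzaldehyde and the other reagents named below.
- The epoxide cascade gives mainly the exocyclic Δ8(12) alkene. Any Δ7 co-product is carried on, because Δ7 is the target alkene.
- The ring-C/decalin relative configuration is taken from the target SMILES, and the epoxidation catalyst enantiomer is matched to it.

**Retrosynthesis**
1. The epoxy-enol ring comes from a quinone monoketal by Weitz–Scheffer epoxidation, Luche reduction and ketal unmasking. The monoketal comes from oxidative dearomatization of a 2,5-dimethoxyarene.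
2. The C11–aryl bond is made by Ni cross-electrophile coupling of a drimanyl iodide with an aryl bromide.
3. The Δ7 alkene comes from the exocyclic Δ8(12) alkene by HAT isomerization.
4. Rings A and B form together in one epoxide-initiated cation–olefin cascade of a (10S,11S)-epoxy-12-OTBS-farnesyl acetate. This sets C4 (4α-CH2OR), C5, C9 and C10. The C3–O is then removed (Barton–McCombie).
5. The epoxy alcohol comes from farnesol by acetylation, SeO2 oxidation of the terminal (E)-methyl, and Sharpless epoxidation (L-DET). The arene ring is attached last.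

**Step 1**
Reactants: 1 (2E,6E)-farnesol
Product: 2 (2E,6E)-farnesyl acetate
Conditions: Ac2O, pyridine, DMAP (cat.), CH2Cl2, 0 °C → rt
Reagents that add atoms: acetic anhydride, CC(=O)OC(C)=O
Why: Simple O-acetylation masks the C1 allylic alcohol so that only the terminal methyl is oxidised in the next step.

**Step 2**
Reactants: 2
Product: 3 (2E,6E,10E)-12-hydroxyfarnesyl acetate
Conditions: SeO2 (cat.), TBHP, salicylic acid, CH2Cl2, rt
Reagents that add atoms: tert-butyl hydroperoxide, CC(C)(C)OO; selenium dioxide, O=[Se]=O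
Why: Riley/Sharpless allylic oxidation of the terminal trisubstituted alkene hydroxylates the methyl trans to the chain, giving the (E)-CH2OH (yield modest, about 30%).

**Step 3**
Reactants: 3
Product: 4 (10S,11S)-10,11-epoxy-12-hydroxyfarnesyl acetate
Conditions: Ti(OiPr)4, L-(+)-DET, TBHP, 4 Å MS, CH2Cl2, –20 °C
Reagents that add atoms: tert-butyl hydroperoxide, CC(C)(C)OO
Why: Sharpless asymmetric epoxidation acts only on the free allylic alcohol alkene, and L-(+)-DET gives the (S,S) trans-epoxide, which sets the absolute configuration of the whole decalin.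

**Step 4**
Reactants: 4
Product: 5 TBS ether of 4
Conditions: TBSCl, imidazole, DMF, rt
Reagents that add atoms: tert-butyldimethylsilyl chloride, CC(C)(C)[Si](C)(C)Cl
Why: Silylation removes the free OH, which would otherwise interfere with the Lewis-acid cascade.

**Step 5**
Reactants: 5
Product: 6 (3β-hydroxy-4α-CH2OTBS-4β-methyl-drim-8(12)-en-11-yl acetate)
Conditions: Me2AlCl, CH2Cl2, –78 → –20 °C
Reagents that add atoms: none
Why: Lewis-acid epoxypolyene (cation–olefin) cyclization proceeds through a chair–chair transition state with inversion at the epoxide carbon C11.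
- The trans-epoxide puts the CH2OTBS group equatorial (4α) and the methyl axial (4β).
- The E,E-olefins give the trans-decalin with 10β-Me, 5α-H and 9α-H (C11 equatorial).
- The epoxide oxygen ends as 3β-OH, and loss of H+ from C12 gives the exocyclic alkene.

**Step 6**
Reactants: 6
Product: 7 O-phenyl thionocarbonate of 6
Conditions: PhOC(S)Cl, DMAP, pyridine, CH2Cl2, rt → 40 °C
Reagents that add atoms: phenyl chlorothionoformate, S=C(Cl)Oc1ccccc1
Why: Acylation of the C3 hydroxyl prepares it for radical deoxygenation, with no stereocentre change.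

**Step 7**
Reactants: 7
Product: 8 (3-deoxy compound)
Conditions: Bu3SnH, AIBN, toluene, 110 °C
Reagents that add atoms: none
Why: Barton–McCombie deoxygenation removes the C3 oxygen; the acetate, TBS ether and 1,1-disubstituted alkene survive.

**Step 8**
Reactants: 8
Product: 9 (C11 primary alcohol)
Conditions: K2CO3, MeOH, rt
Reagents that add atoms: none
Why: Methanolysis of the primary acetate leaves the TBS ether intact.

**Step 9**
Reactants: 9
Product: 10 (11-iodo compound)
Conditions: I2, PPh3, imidazole, toluene, 80 °C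
Reagents that add atoms: iodine, II
Why: Appel-type iodination (Garegg–Samuelsson conditions) converts the hindered primary alcohol to the iodide with the C9 stereocentre untouched.

**Step 10**
Reactants: 11 4-bromo-2,5-dimethoxybenzaldehyde
Product: 12 (4-bromo-2,5-dimethoxyphenyl)methanol
Conditions: NaBH4, MeOH/THF, 0 °C
Reagents that add atoms: none
Why: Chemoselective aldehyde reduction.

**Step 11**
Reactants: 12
Product: 13 TBS ether of 12
Conditions: TBSCl, imidazole, DMF, rt
Reagents that add atoms: tert-butyldimethylsilyl chloride, CC(C)(C)[Si](C)(C)Cl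
Why: Silyl protection of the benzylic alcohol for the coupling and the oxidations that follow.

**Step 12**
Reactants: 10, 13
Product: 14 (11-aryl-drim-8(12)-ene)
Conditions: NiBr2·glyme (10 mol%), dtbbpy (10 mol%), Mn, NaI, DMA, rt–50 °C
Reagents that add atoms: none (the aryl group comes from 13)
Why: Ni-catalysed cross-electrophile coupling captures the primary radical generated from the neopentyl-like iodide at an aryl–Ni species, forming C(sp3)–C(sp2) with no effect on C9.

**Step 13**
Reactants: 14
Product: 15 (Δ7 isomer)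
Conditions: Co(salen)Cl (2 mol%), PhSiH3 (5 mol%), PhH, rt
Reagents that add atoms: none
Why: Co–H hydrogen-atom transfer to the exocyclic CH2 gives the tertiary C8 radical, and H-abstraction from the less hindered C7 gives the trisubstituted Δ7-8-methyl alkene of the target.

**Step 14**
Reactants: 15
Product: 16 (quinone monoketal)
Conditions: PIFA, MeOH, NaHCO3, 0 °C
Reagents that add atoms: methanol, CO
Why: Hypervalent-iodine oxidative dearomatization of the p-dimethoxyarene in MeOH puts the dimethyl ketal next to the smaller CH2OTBS carbon and the C=O next to the bulky alkyl-bearing carbon.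

**Step 15**
Reactants: 16
Product: 17 (epoxy enone ketal)
Conditions: H2O2 (30% aq.), 9-amino-9-deoxy-epi-quinine·TFA salt (20 mol%), MeCN, rt
Reagents that add atoms: hydrogen peroxide, OO
Why: Weitz–Scheffer nucleophilic epoxidation is regiospecific. HOO– adds at the unsubstituted β-carbon (C2), whereas the other enone β-carbon (C4) bears CH2OTBS and the Δ7 alkene is inert, so only the alkyl-substituted alkene is epoxidised. The chiral amine catalyst sets the epoxide face relative to the decalin.

**Step 16**
Reactants: 17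
Product: 18 (6R-allylic alcohol ketal)
Conditions: NaBH4, CeCl3·7H2O, MeOH, –78 °C
Reagents that add atoms: none
Why: Luche 1,2-reduction delivers hydride to the face anti to the bulky C11 substituent (syn to the epoxide oxygen). This gives the C6 alcohol cis to C11 and trans to the epoxide, as in the target.

**Step 17**
Reactants: 18
Product: 19 (epoxy enone, C6-OTES)
Conditions: TESOTf, 2,4,6-collidine, CH2Cl2, 0 °C; then H2O
Reagents that add atoms: triethylsilyl triflate, CC[Si](CC)(CC)OS(=O)(=O)C(F)(F)F; water, O
Why: Non-acidic ketal cleavage (via the collidinium salt, then hydrolysis) unmasks the C3 ketone, which is now conjugated with C4=C5, while the acid-sensitive epoxide survives. The C6 hydroxyl is silylated in the same operation.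

**Step 18**
Reactants: 19
Product: 20 Epoxypholamin A
Conditions: HF·pyridine, THF/pyridine, 0 °C → rt
Reagents that add atoms: none
Why: Buffered fluoride removes the two TBS ethers and the TES ether without touching the epoxy enone or the Δ7 alkene.

**Compound list**

| No. | Name | SMILES | Role |
|---|---|---|---|
| 1 | (2E,6E)-farnesol | CC(C)=CCC/C(C)=C/CC/C(C)=C/CO | starting material |
| 2 | (2E,6E)-farnesyl acetate | CC(C)=CCC/C(C)=C/CC/C(C)=C/COC(C)=O | intermediate |
| 3 | (2E,6E,10E)-12-hydroxyfarnesyl acetate | OC/C(C)=C/CC/C(C)=C/CC/C(C)=C/COC(C)=O | intermediate |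
| 4 | (10S,11S)-10,11-epoxy-12-hydroxyfarnesyl acetate | OC[C@]1(C)O[C@H]1CC/C(C)=C/CC/C(C)=C/COC(C)=O | intermediate |
| 5 | 12-OTBS epoxide | CC(C)(C)[Si](C)(C)OC[C@]1(C)O[C@H]1CC/C(C)=C/CC/C(C)=C/COC(C)=O | intermediate |
| 6 | 3β-hydroxy-4α-CH2OTBS-drim-8(12)-en-11-yl acetate | C=C1CC[C@H]2[C@](C)(CO[Si](C)(C)C(C)(C)C)[C@@H](O)CC[C@]2(C)[C@H]1COC(C)=O | intermediate |
| 7 | 3-O-phenyl thionocarbonate of 6 | C=C1CC[C@H]2[C@](C)(CO[Si](C)(C)C(C)(C)C)[C@@H](OC(=S)Oc3ccccc3)CC[C@]2(C)[C@H]1COC(C)=O | intermediate |
| 8 | 3-deoxy acetate | C=C1CC[C@H]2[C@](C)(CO[Si](C)(C)C(C)(C)C)CCC[C@]2(C)[C@H]1COC(C)=O | intermediate |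
| 9 | C11 primary alcohol | C=C1CC[C@H]2[C@](C)(CO[Si](C)(C)C(C)(C)C)CCC[C@]2(C)[C@H]1CO | intermediate |
| 10 | 11-iodide | C=C1CC[C@H]2[C@](C)(CO[Si](C)(C)C(C)(C)C)CCC[C@]2(C)[C@H]1CI | intermediate |
| 11 | 4-bromo-2,5-dimethoxybenzaldehyde | COc1cc(C=O)c(OC)cc1Br | starting material |
| 12 | (4-bromo-2,5-dimethoxyphenyl)methanol | COc1cc(CO)c(OC)cc1Br | intermediate |
| 13 | aryl bromide TBS ether | COc1cc(CO[Si](C)(C)C(C)(C)C)c(OC)cc1Br | intermediate |
| 14 | 11-aryl-drim-8(12)-ene | C=C1CC[C@H]2[C@](C)(CO[Si](C)(C)C(C)(C)C)CCC[C@]2(C)[C@H]1Cc1cc(OC)c(CO[Si](C)(C)C(C)(C)C)cc1OC | intermediate |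
| 15 | Δ7 isomer of 14 | CC1=CC[C@H]2[C@](C)(CO[Si](C)(C)C(C)(C)C)CCC[C@]2(C)[C@H]1Cc1cc(OC)c(CO[Si](C)(C)C(C)(C)C)cc1OC | intermediate |
| 16 | quinone monoketal | CC1=CC[C@H]2[C@](C)(CO[Si](C)(C)C(C)(C)C)CCC[C@]2(C)[C@H]1CC1=CC(OC)(OC)C(CO[Si](C)(C)C(C)(C)C)=CC1=O | intermediate |
| 17 | epoxy enone ketal | CC1=CC[C@H]2[C@](C)(CO[Si](C)(C)C(C)(C)C)CCC[C@]2(C)[C@H]1C[C@@]12O[C@@H]1C(OC)(OC)C(CO[Si](C)(C)C(C)(C)C)=CC2=O | intermediate |
| 18 | 6R-allylic alcohol ketal | CC1=CC[C@H]2[C@](C)(CO[Si](C)(C)C(C)(C)C)CCC[C@]2(C)[C@H]1C[C@@]12O[C@@H]1C(OC)(OC)C(CO[Si](C)(C)C(C)(C)C)=C[C@H]2O | intermediate |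
| 19 | epoxy enone, C6-OTES, two TBS ethers | CC1=CC[C@H]2[C@](C)(CO[Si](C)(C)C(C)(C)C)CCC[C@]2(C)[C@H]1C[C@@]12O[C@@H]1C(=O)C(CO[Si](C)(C)C(C)(C)C)=C[C@H]2O[Si](CC)(CC)CC | intermediate |
| 20 | Epoxypholamin A | CC1=CC[C@H]2[C@](C)(CO)CCC[C@]2(C)[C@H]1C[C@@]12O[C@@H]1C(=O)C(CO)=C[C@H]2O | target |

**Totals**
- Total steps: 18.
- Longest linear sequence: 16 (steps 1–9, then 12–18). Steps 10–11 build the aryl bromide in parallel.

**Three steps most likely to fail**
1. **Step 5 (epoxide cascade).** The CH2OTBS group destabilises the tertiary cation, so yield and the Δ8(12)/Δ7/Δ8(9) ratio may be poor.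
   - Fallback: start from (S)-Wieland–Miescher ketone, do 4-methylation then 4-hydroxymethylation of the Δ5-3-ketone (second electrophile enters α), and build ring B separately.
2. **Step 15 (catalytic epoxidation).** The catalyst may not override the weak facial bias from the remote decalin, giving diastereomeric mixtures.
   - Fallback: a convergent route that fixes the ring stereochemistry from the chiral pool. Add decalinyl-CH2MgBr/CeCl3 to a shikimic-acid-derived α-sulfonyloxy cyclohexenone ketone to form the epoxide by alkoxide closure.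
3. **Step 12 (Ni coupling).** The hindered neopentyl-type radical may give homoallyl rearrangement, reduction or dimerisation.
   - Fallback: a polar coupling. Oxidise alcohol 9 to the aldehyde, add the aryllithium from 13 (Li–Br exchange), then remove the benzylic OH with Et3SiH/TFA.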